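**Plan**

- Retrosynthesis: after the MOM and tert-butyl groups, the C6–C7 bond of the carbocycle (C4a–C5–C6–C7–C8–C8a) is cut. The C6 ketone beside the tertiary carbinol C7 is an α-ketol, and in the ring-opened keto-aldehyde C8–H lies α to the C7 ketone and can epimerise.
- The resulting monocyclic (4H-pyran-4-ylidene)acetaldehyde is cut at the acrylate C=C (Wittig), at C4a=C5 (ethynyl addition to a pyranone C=O, Meyer–Schuster shift), at the C8–O ester bond (Mitsunobu) and at C8a–C8 (Nozaki–Hiyama–Kishi).
- Forward: the pyran ring is that of kojic acid throughout. The C8/C7 chain is joined first, then the orsellinate, the C5–C6 two-carbon unit and the acrylate; the carbocycle closes last.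
- Stereochemistry: C7 and C8 both arise in the ring closure (catalyst-controlled ketone face, dynamic kinetic resolution at C8). The lactaldehyde centre is sacrificial (oxidised to the C7 ketone), and the acrylate is E from the stabilised ylide.

Key step: step 11

Remarks on the chemistry:
- Isochromene numbering of the target (C1, O2, C3, C4, C4a, C5–C8, C8a) is used for all intermediates. TBS = tert-butyldimethylsilyl, MOM = methoxymethyl.
- C8 is carried as an epimer mixture from the coupling step onward, because it is equilibrated in the key step. The exocyclic alkene of the pyranylidene acetaldehydes is a push–pull alkene that isomerises freely; SMILES show the reactive geometry (formyl syn to C8a).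
- Assumption: the (5aR,10bS) antipode of the aminoindanol-derived triazolium salt is taken as the one that delivers (7R,8R); both antipodes are catalogue items, so the sense would be fixed in a first trial.
- Assumption: (S)-2-(tert-butyldimethylsilyloxy)propanal is bought (otherwise two standard steps from ethyl (S)-lactate).

**Route**

Step 1
Reactants: 1 orsellinic acid (2,4-dihydroxy-6-methylbenzoic acid)
Product: 2 methoxymethyl 2,4-bis(methoxymethoxy)-6-methylbenzoate
Conditions: NaH (3.3 equiv), MOMCl (3.5 equiv), DMF, 0 → 23 °C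
Reagents that add atoms: chloromethyl methyl ether, COCCl
Why: Exhaustive Williamson-type O-alkylation of the carboxylate and both phenoxides removes any need for regiocontrol.

Step 2
Reactants: 2 methoxymethyl 2,4-bis(methoxymethoxy)-6-methylbenzoate
Product: 3 2,4-bis(methoxymethoxy)-6-methylbenzoic acid
Conditions: LiOH, THF–MeOH–H2O, 50 °C; then cold 1 M HCl to pH 4
Reagents that add atoms: lithium hydroxide (hydroxide oxygen), [Li+].[OH-]
Why: Saponification: the acylal-type methoxymethyl ester is cleaved far more readily than the aryl MOM ethers, so only the acid is unmasked.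

Step 3
Reactants: 4 kojic acid (5-hydroxy-2-(hydroxymethyl)-4H-pyran-4-one)
Product: 5 2-[(tert-butyldimethylsilyloxy)methyl]-5-hydroxy-4H-pyran-4-one
Conditions: TBSCl (1.05 equiv), imidazole, DMF, 0 → 23 °C
Reagents that add atoms: tert-butyldimethylsilyl chloride, CC(C)(C)[Si](C)(C)Cl
Why: Silylation of the primary alcohol is preferred over the acidic, hydrogen-bonded enolic 5-OH, whose silyl ether would not survive work-up.

Step 4
Reactants: 5 2-[(tert-butyldimethylsilyloxy)methyl]-5-hydroxy-4H-pyran-4-one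
Product: 6 6-[(tert-butyldimethylsilyloxy)methyl]-4-oxo-4H-pyran-3-yl trifluoromethanesulfonate
Conditions: Tf2O, pyridine, CH2Cl2, −20 → 0 °C
Reagents that add atoms: trifluoromethanesulfonic anhydride, O=S(=O)(OS(=O)(=O)C(F)(F)F)C(F)(F)F
Why: O-Sulfonylation of the enolic hydroxyl gives an electron-poor alkenyl triflate, the handle for C–C bond formation at C8a.

Step 5
Reactants: 6 6-[(tert-butyldimethylsilyloxy)methyl]-4-oxo-4H-pyran-3-yl trifluoromethanesulfonate; 7 (S)-2-(tert-butyldimethylsilyloxy)propanal (2 equiv)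
Product: 8 2-[(tert-butyldimethylsilyloxy)methyl]-5-[(2S)-2-(tert-butyldimethylsilyloxy)-1-hydroxypropyl]-4H-pyran-4-one (both C8 epimers)
Conditions: CrCl2 (4 equiv), NiCl2 (2 mol %), degassed DMF, 23 °C
Reagents that add atoms: none
Why: Nozaki–Hiyama–Kishi coupling: nickel inserts into the alkenyl triflate and the alkenylchromium(III) species adds only to the aldehyde, not to the vinylogous ester carbonyl; the new carbinol forms as an epimer mixture, which is immaterial because C8 is equilibrated in step 11.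

Step 6
Reactants: 8 2-[(tert-butyldimethylsilyloxy)methyl]-5-[(2S)-2-(tert-butyldimethylsilyloxy)-1-hydroxypropyl]-4H-pyran-4-one; 3 2,4-bis(methoxymethoxy)-6-methylbenzoic acid
Product: 9 (2S)-2-(tert-butyldimethylsilyloxy)-1-{6-[(tert-butyldimethylsilyloxy)methyl]-4-oxo-4H-pyran-3-yl}propyl 2,4-bis(methoxymethoxy)-6-methylbenzoate (both C8 epimers)
Conditions: PPh3, DIAD, toluene, 0 → 23 °C
Reagents that add atoms: none
Why: Mitsunobu esterification forms the ester by O-alkylation of the carboxylate, which avoids acyl transfer at the di-ortho-substituted benzoyl carbon; inversion at C8 is of no consequence.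

Step 7
Reactants: 9 (2S)-2-(tert-butyldimethylsilyloxy)-1-{6-[(tert-butyldimethylsilyloxy)methyl]-4-oxo-4H-pyran-3-yl}propyl 2,4-bis(methoxymethoxy)-6-methylbenzoate
Product: 11 (2S)-2-(tert-butyldimethylsilyloxy)-1-{6-[(tert-butyldimethylsilyloxy)methyl]-4-(2-oxoethylidene)-4H-pyran-3-yl}propyl 2,4-bis(methoxymethoxy)-6-methylbenzoate, via 4-ethynyl-4H-pyran-4-ol 10 (not isolated)
Conditions: HC≡CMgBr (3 equiv), THF, −40 → 0 °C; then PPTS, THF–H2O (10:1), 23 °C
Reagents that add atoms: ethynylmagnesium bromide, C#C[Mg]Br; water, O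
Why: 1,2-Addition of the alkynyl Grignard reagent to the pyranone carbonyl (the hindered aryl ester should be spared) gives a carbinol that ionises under mild acid to a 4-ethynylpyrylium ion; water adds at the alkyne terminus and tautomerisation (Meyer–Schuster rearrangement) ends in the push–pull enal as the thermodynamic sink.

Step 8
Reactants: 11 (2S)-2-(tert-butyldimethylsilyloxy)-1-{6-[(tert-butyldimethylsilyloxy)methyl]-4-(2-oxoethylidene)-4H-pyran-3-yl}propyl 2,4-bis(methoxymethoxy)-6-methylbenzoate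
Product: 12 (2S)-2-hydroxy-1-[6-(hydroxymethyl)-4-(2-oxoethylidene)-4H-pyran-3-yl]propyl 2,4-bis(methoxymethoxy)-6-methylbenzoate
Conditions: HF·pyridine, pyridine, THF, 0 → 23 °C
Reagents that add atoms: none
Why: Buffered fluoride desilylation should remove both TBS ethers, leave the aryl MOM ethers intact and avoid base-induced migration of the hindered aroyl group to the freed C7 hydroxyl.

Step 9
Reactants: 12 (2S)-2-hydroxy-1-[6-(hydroxymethyl)-4-(2-oxoethylidene)-4H-pyran-3-yl]propyl 2,4-bis(methoxymethoxy)-6-methylbenzoate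
Product: 13 1-[6-formyl-4-(2-oxoethylidene)-4H-pyran-3-yl]-2-oxopropyl 2,4-bis(methoxymethoxy)-6-methylbenzoate (C8 stereorandom)
Conditions: Dess–Martin periodinane (3 equiv), CH2Cl2, 0 → 23 °C
Reagents that add atoms: none
Why: Dess–Martin oxidation should convert the primary allylic alcohol into the aldehyde and the secondary alcohol into the C7 methyl ketone in one near-neutral operation.

Step 10
Reactants: 13 1-[6-formyl-4-(2-oxoethylidene)-4H-pyran-3-yl]-2-oxopropyl 2,4-bis(methoxymethoxy)-6-methylbenzoate; 14 tert-butyl (triphenylphosphoranylidene)acetate (1.05 equiv)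
Product: 15 tert-butyl (E)-3-{5-[1-(2,4-bis(methoxymethoxy)-6-methylbenzoyloxy)-2-oxopropyl]-4-(2-oxoethylidene)-4H-pyran-2-yl}acrylate (C8 stereorandom)
Conditions: CH2Cl2, −20 → 0 °C
Reagents that add atoms: none
Why: The stabilised Wittig ylide is E-selective and should attack the ring formyl group in preference to the ketone and to the exocyclic formyl group, which is a doubly vinylogous formate deactivated by the ring oxygen.

Step 11
Reactants: 15 tert-butyl (E)-3-{5-[1-(2,4-bis(methoxymethoxy)-6-methylbenzoyloxy)-2-oxopropyl]-4-(2-oxoethylidene)-4H-pyran-2-yl}acrylate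
Product: 16 tert-butyl (E)-3-[(7R,8R)-8-(2,4-bis(methoxymethoxy)-6-methylbenzoyloxy)-7-hydroxy-7-methyl-6-oxo-7,8-dihydro-6H-isochromen-3-yl]acrylate
Conditions: (5aR,10bS)-2-mesityl-5a,10b-dihydro-4H,6H-indeno[2,1-b][1,2,4]triazolo[4,3-d][1,4]oxazin-2-ium chloride (20 mol %), DBU (40 mol %), 4 Å MS, toluene, 23 → 40 °C
Reagents that add atoms: none
Why: The triazolylidene freed by DBU adds to the C6 formyl group and, after proton transfer, gives the Breslow enaminol, whose acyl-anion carbon attacks the C7 methyl ketone; collapse of the adduct releases the carbene and the C6 ketone. The closest known reaction type is the triazolium-catalysed intramolecular crossed aldehyde–ketone benzoin, including its dynamic kinetic variants on ketones with an acidic α-stereocentre. The carbocycle closes in a 6-exo-trig mode onto the ketone carbonyl, after the exocyclic alkene has isomerised so that the formyl group faces the C8 chain. C7 is set by the catalyst, whose aminoindanol wall shields one face of the enaminol while the enaminol O–H hydrogen-bonds the ketone oxygen; C8 is set by dynamic kinetic resolution, the faster-reacting epimer placing the aroyloxy group pseudo-equatorial and anti to the forming bond (polar Felkin–Anh), which puts 7-OH and 8-O cis. The step needs C8 epimerisation by DBU (C8–H is α to the ketone, α to the acyloxy group and allylic) to outrun ring closure and acyl-anion rather than homoenolate reactivity, which the fully substituted β-carbon C4a and the 6-exo geometry favour, while the di-ortho-substituted aroyl group resists migration through the enediolate. The new C6 ketone regains vinylogous-ester conjugation with the pyran oxygen, so closure should be effectively irreversible, and C8, no longer α to a carbonyl, is then fixed.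

Step 12
Reactants: 16 tert-butyl (E)-3-[(7R,8R)-8-(2,4-bis(methoxymethoxy)-6-methylbenzoyloxy)-7-hydroxy-7-methyl-6-oxo-7,8-dihydro-6H-isochromen-3-yl]acrylate
Product: 17 (E)-3-[(7R,8R)-8-(2,4-dihydroxy-6-methylbenzoyloxy)-7-hydroxy-7-methyl-6-oxo-7,8-dihydro-6H-isochromen-3-yl]acrylic acid
Conditions: TFA–CH2Cl2 (1:3), H2O (5 equiv), 0 → 23 °C
Reagents that add atoms: none
Why: Acidolysis: the aryl MOM acetals hydrolyse and the tert-butyl ester loses isobutene, while the tertiary carbinol α to the ketone cannot ionise and neither stereocentre is touched.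

**Compound list**

1 | orsellinic acid | Cc1cc(O)cc(O)c1C(=O)O | starting material
2 | methoxymethyl 2,4-bis(methoxymethoxy)-6-methylbenzoate | Cc1cc(OCOC)cc(OCOC)c1C(=O)OCOC | intermediate
3 | 2,4-bis(methoxymethoxy)-6-methylbenzoic acid | Cc1cc(OCOC)cc(OCOC)c1C(=O)O | intermediate
4 | kojic acid | OCC1=CC(=O)C(O)=CO1 | starting material
5 | 2-[(tert-butyldimethylsilyloxy)methyl]-5-hydroxy-4H-pyran-4-one | CC(C)(C)[Si](C)(C)OCC1=CC(=O)C(O)=CO1 | intermediate
6 | 6-[(tert-butyldimethylsilyloxy)methyl]-4-oxo-4H-pyran-3-yl trifluoromethanesulfonate | CC(C)(C)[Si](C)(C)OCC1=CC(=O)C(OS(=O)(=O)C(F)(F)F)=CO1 | intermediate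
7 | (S)-2-(tert-butyldimethylsilyloxy)propanal | C[C@H](O[Si](C)(C)C(C)(C)C)C=O | starting material
8 | 2-[(TBS-oxy)methyl]-5-[(2S)-2-(TBS-oxy)-1-hydroxypropyl]-4H-pyran-4-one, C8 epimer mixture | C[C@H](O[Si](C)(C)C(C)(C)C)C(O)C1=COC(CO[Si](C)(C)C(C)(C)C)=CC1=O | intermediate
9 | (2S)-2-(TBS-oxy)-1-{6-[(TBS-oxy)methyl]-4-oxo-4H-pyran-3-yl}propyl 2,4-bis(methoxymethoxy)-6-methylbenzoate, C8 epimer mixture | C[C@H](O[Si](C)(C)C(C)(C)C)C(OC(=O)c1c(C)cc(OCOC)cc1OCOC)C1=COC(CO[Si](C)(C)C(C)(C)C)=CC1=O | intermediate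
10 | 4-ethynyl-4-hydroxy-4H-pyran adduct of 9 (C4 carbinol, not isolated) | C[C@H](O[Si](C)(C)C(C)(C)C)C(OC(=O)c1c(C)cc(OCOC)cc1OCOC)C1=COC(CO[Si](C)(C)C(C)(C)C)=CC1(O)C#C | intermediate
11 | (2S)-2-(TBS-oxy)-1-{6-[(TBS-oxy)methyl]-4-(2-oxoethylidene)-4H-pyran-3-yl}propyl 2,4-bis(methoxymethoxy)-6-methylbenzoate | C[C@H](O[Si](C)(C)C(C)(C)C)C(OC(=O)c1c(C)cc(OCOC)cc1OCOC)C1=COC(CO[Si](C)(C)C(C)(C)C)=C\C1=C\C=O | intermediate
12 | (2S)-2-hydroxy-1-[6-(hydroxymethyl)-4-(2-oxoethylidene)-4H-pyran-3-yl]propyl 2,4-bis(methoxymethoxy)-6-methylbenzoate | C[C@H](O)C(OC(=O)c1c(C)cc(OCOC)cc1OCOC)C1=COC(CO)=C\C1=C\C=O | intermediate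
13 | 1-[6-formyl-4-(2-oxoethylidene)-4H-pyran-3-yl]-2-oxopropyl 2,4-bis(methoxymethoxy)-6-methylbenzoate, C8 stereorandom | CC(=O)C(OC(=O)c1c(C)cc(OCOC)cc1OCOC)C1=COC(C=O)=C\C1=C\C=O | intermediate
14 | tert-butyl (triphenylphosphoranylidene)acetate | CC(C)(C)OC(=O)C=P(c1ccccc1)(c1ccccc1)c1ccccc1 | starting material
15 | tert-butyl (E)-3-{5-[1-(2,4-bis(methoxymethoxy)-6-methylbenzoyloxy)-2-oxopropyl]-4-(2-oxoethylidene)-4H-pyran-2-yl}acrylate, C8 stereorandom | Cc1cc(OCOC)cc(OCOC)c1C(=O)OC(C(C)=O)C1=COC(/C=C/C(=O)OC(C)(C)C)=C\C1=C\C=O | intermediate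
16 | tert-butyl (E)-3-[(7R,8R)-8-(2,4-bis(methoxymethoxy)-6-methylbenzoyloxy)-7-hydroxy-7-methyl-6-oxo-7,8-dihydro-6H-isochromen-3-yl]acrylate | Cc1cc(OCOC)cc(OCOC)c1C(=O)O[C@@H]1C2=COC(/C=C/C(=O)OC(C)(C)C)=CC2=CC(=O)[C@]1(C)O | intermediate
17 | (E)-3-[(7R,8R)-8-(2,4-dihydroxy-6-methylbenzoyloxy)-7-hydroxy-7-methyl-6-oxo-7,8-dihydro-6H-isochromen-3-yl]acrylic acid | Cc1cc(O)cc(O)c1C(=O)O[C@@H]1C2=COC(/C=C/C(=O)O)=CC2=CC(=O)[C@]1(C)O | target

**Count**

Total steps: 12. Longest linear sequence: 10 (kojic acid, steps 3–12).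

**Steps most likely to fail**

1. Step 11. The carbene may add too slowly to the donor-stabilised formyl group. More likely, the catalyst may discriminate poorly between the two interconverting C8 epimers and the two ketone faces, giving low enantio- or diastereoselection; base-induced enolate chemistry at C8 (aroyl shift, five-membered aldol) may also compete. Fallback, setting out from 15 and returning at 16: ring closure and absolute stereocontrol are separated. 15 would be cyclised with the achiral 2-mesityl-6,7-dihydro-5H-pyrrolo[2,1-c][1,2,4]triazolium salt and DBU, so that only the cis/trans relationship is left to substrate control. This should give racemic cis material, that is 16 together with its antipode, tert-butyl (E)-3-[(7S,8S)-8-(2,4-bis(methoxymethoxy)-6-methylbenzoyloxy)-7-hydroxy-7-methyl-6-oxo-7,8-dihydro-6H-isochromen-3-yl]acrylate F1. The enantiomers would then be separated on a chiral stationary phase, and the route resumes at 16.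

2. Step 7. The alkynyl Grignard reagent may be consumed by the aryl ester, the aroyl group may shift to the tertiary magnesium alkoxide of 10, or 1,2-addition may be blocked by the bulky substituent at C8a. Fallback, setting out from 6 and returning at 11: the two-carbon homologation is done before the side chain exists. Triflate 6 with ethynylmagnesium bromide should give the 4-ethynyl-4-hydroxy-4H-pyran-3-yl triflate F2 (not isolated), which under PPTS in wet THF rearranges to 6-[(tert-butyldimethylsilyloxy)methyl]-4-(2-oxoethylidene)-4H-pyran-3-yl trifluoromethanesulfonate F3. Nozaki–Hiyama–Kishi coupling of F3 with 7 would then give {5-[(2S)-2-(tert-butyldimethylsilyloxy)-1-hydroxypropyl]-2-[(tert-butyldimethylsilyloxy)methyl]-4H-pyran-4-ylidene}acetaldehyde F4; the alkenylchromium species should add to the aliphatic aldehyde much faster than to the vinylogous formyl group. Mitsunobu esterification of F4 with 3 under the conditions of step 6 leads to 11.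

3. Step 5. The triflate may be lost reductively (protonation of the alkenyl-metal species), or transmetalation to chromium may fail on this vinylogous ester. Fallback, setting out from 6 and returning at 13: C8 is introduced as an aldehyde and C7 as an acyl-anion equivalent.
   - Stille coupling of 6 with tributyl(vinyl)tin (Pd(PPh3)4, LiCl, dioxane) should give 2-[(tert-butyldimethylsilyloxy)methyl]-5-vinyl-4H-pyran-4-one F5.
   - Lemieux–Johnson cleavage (OsO4 cat., NaIO4, 2,6-lutidine) gives 6-[(tert-butyldimethylsilyloxy)methyl]-4-oxo-4H-pyran-3-carbaldehyde F6.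
   - 1-Ethoxyvinyllithium (ethyl vinyl ether, t-BuLi, THF, −78 °C) adds to the formyl group to give 2-[(tert-butyldimethylsilyloxy)methyl]-5-(2-ethoxy-1-hydroxyprop-2-en-1-yl)-4H-pyran-4-one F7.
   - Mitsunobu esterification with 3 gives its 2,4-bis(methoxymethoxy)-6-methylbenzoate F8.
   - Ethynylmagnesium bromide then gives the 4-ethynyl-4-hydroxy-4H-pyran carbinol F9 (not isolated); dilute aqueous acid effects the Meyer–Schuster shift and hydrolyses the enol ether, giving 1-{6-[(tert-butyldimethylsilyloxy)methyl]-4-(2-oxoethylidene)-4H-pyran-3-yl}-2-oxopropyl 2,4-bis(methoxymethoxy)-6-methylbenzoate F10.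
   - HF·pyridine gives the hydroxymethyl keto-enal 1-[6-(hydroxymethyl)-4-(2-oxoethylidene)-4H-pyran-3-yl]-2-oxopropyl 2,4-bis(methoxymethoxy)-6-methylbenzoate F11, and Dess–Martin oxidation returns the route to 13.

Further compounds
F1 | step 11 | tert-butyl (E)-3-[(7S,8S)-8-(2,4-bis(methoxymethoxy)-6-methylbenzoyloxy)-7-hydroxy-7-methyl-6-oxo-7,8-dihydro-6H-isochromen-3-yl]acrylate (antipode of 16) | Cc1cc(OCOC)cc(OCOC)c1C(=O)O[C@H]1C2=COC(/C=C/C(=O)OC(C)(C)C)=CC2=CC(=O)[C@@]1(C)O
F2 | step 7 | 6-[(tert-butyldimethylsilyloxy)methyl]-4-ethynyl-4-hydroxy-4H-pyran-3-yl trifluoromethanesulfonate (not isolated) | CC(C)(C)[Si](C)(C)OCC1=CC(O)(C#C)C(OS(=O)(=O)C(F)(F)F)=CO1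
F3 | step 7 | 6-[(tert-butyldimethylsilyloxy)methyl]-4-(2-oxoethylidene)-4H-pyran-3-yl trifluoromethanesulfonate | CC(C)(C)[Si](C)(C)OCC1=CC(=CC=O)C(OS(=O)(=O)C(F)(F)F)=CO1
F4 | step 7 | {5-[(2S)-2-(tert-butyldimethylsilyloxy)-1-hydroxypropyl]-2-[(tert-butyldimethylsilyloxy)methyl]-4H-pyran-4-ylidene}acetaldehyde | C[C@H](O[Si](C)(C)C(C)(C)C)C(O)C1=COC(CO[Si](C)(C)C(C)(C)C)=CC1=CC=O
F5 | step 5 | 2-[(tert-butyldimethylsilyloxy)methyl]-5-vinyl-4H-pyran-4-one | CC(C)(C)[Si](C)(C)OCC1=CC(=O)C(C=C)=CO1
F6 | step 5 | 6-[(tert-butyldimethylsilyloxy)methyl]-4-oxo-4H-pyran-3-carbaldehyde | CC(C)(C)[Si](C)(C)OCC1=CC(=O)C(C=O)=CO1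
F7 | step 5 | 2-[(tert-butyldimethylsilyloxy)methyl]-5-(2-ethoxy-1-hydroxyprop-2-en-1-yl)-4H-pyran-4-one | CCOC(=C)C(O)C1=COC(CO[Si](C)(C)C(C)(C)C)=CC1=O
F8 | step 5 | 1-{6-[(tert-butyldimethylsilyloxy)methyl]-4-oxo-4H-pyran-3-yl}-2-ethoxyprop-2-en-1-yl 2,4-bis(methoxymethoxy)-6-methylbenzoate | CCOC(=C)C(OC(=O)c1c(C)cc(OCOC)cc1OCOC)C1=COC(CO[Si](C)(C)C(C)(C)C)=CC1=O
F9 | step 5 | 4-ethynyl-4-hydroxy-4H-pyran adduct of F8 (not isolated) | CCOC(=C)C(OC(=O)c1c(C)cc(OCOC)cc1OCOC)C1=COC(CO[Si](C)(C)C(C)(C)C)=CC1(O)C#C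
F10 | step 5 | 1-{6-[(tert-butyldimethylsilyloxy)methyl]-4-(2-oxoethylidene)-4H-pyran-3-yl}-2-oxopropyl 2,4-bis(methoxymethoxy)-6-methylbenzoate | CC(=O)C(OC(=O)c1c(C)cc(OCOC)cc1OCOC)C1=COC(CO[Si](C)(C)C(C)(C)C)=CC1=CC=O
F11 | step 5 | 1-[6-(hydroxymethyl)-4-(2-oxoethylidene)-4H-pyran-3-yl]-2-oxopropyl 2,4-bis(methoxymethoxy)-6-methylbenzoate | CC(=O)C(OC(=O)c1c(C)cc(OCOC)cc1OCOC)C1=COC(CO)=CC1=CC=O
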